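Count this flask in equivalents of partner rather than in minutes.

| flask | substrate | partner | remark | time |
|---|---|---|---|---|
| west | 0.047 M | 1.1 equiv | the very flask that is asked about, followed so far |  |
| flask | 0.047 M | 1.10 equiv |  | 5.0 h |

- west (time / min: first product / %, substrate / %): 25.0: 16.7, 82.3; 60.0: 31.2, 70.4; 120: 39.8, 57.6; 300: 50.4, 47.8

(scatter of a reading: 1 percentage point)

* first product, in percent of the substrate first charged, at 5.0 h
* what to do for the largest gain in first product; "none" if nothing gains more than 2 percentage points (autumn / dusk / winter / midnight / none)
* first product present, in percent of the substrate first charged, after dusk
* first product present, in percent of the substrate first charged, after midnight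

- autumn: at 5.0 h add partner, 50.0% of the amount charged, then wait 5.0 h
- dusk: at 5.0 h add substrate, 50.0% of the amount charged, then wait 5.0 h
- winter: change nothing and wait 5.0 h more
- midnight: at 5.0 h take out 90% of the released group then present, then wait 5.0 h

- the volume of additions can be left aside
- the numbers in the tables scatter with a standard deviation of 1 percentage point
- a reading or a percentage of first product counts all its forms, free or not

In the west run, the asked flask itself, the rate per substrate (a pseudo-first-order rate that follows the partner present) is 0.00779 /min over the first stretch and 0.00334 /min and 0.00104 /min over the last two. Spent one for one with substrate, partner would keep 52.5% of its charge at the last reading, yet that rate has fallen to 13.4% of its first value. My reckoning therefore supposes that partner is also lost another way and that no back step runs, which these readings do not test.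

Divide the substrate's fractional rate by the partner's fractional loss and time drops out. I take that ratio as steady, a rough rule and not an exact one, so that each equivalent gives about the same fall in the logarithm of substrate. Reading the flask as stopped at 300 min, that fall is 0.738, or 0.671 per equivalent, so autumn's partner gains 15 percentage points.

The weak link is that stop. The rate per substrate is still falling at 0.00977 /min, and its end value over this gives a tail of 0.0441. That gives 0.711 for the reach, the average fall in the logarithm of substrate per equivalent of partner charged. By this reckoning dusk gains 4.2 points, winter and midnight each gain 2.1 points, and autumn gains 17 points, more than either. I commit to 50.4% now and to autumn. That puts dusk at 54.6% and midnight at 52.5%.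

The forecast differs: “a reversible model reaches a plateau”, giving 50.5% now, midnight as best, 61% after dusk and 65.3% after midnight.

The flask gives 51.4%, and autumn gains 19 points, with 54.2% after dusk and 53.3% after midnight.

    partner → decomposed reagent (k = 8.58 × 10⁻⁵ /s)
    crystals ⇌ first product, rate k2*(cs2 - [first product]) while solid is left; crystals form when [first product] > cs2 (solubility = 3.60 mM, k = 0.00210 /s)
    partner + first product → double product + released group (k = 1.43 × 10⁻⁴ /M/s)
    substrate + partner → first product + released group (k = 0.00290 /M/s)
    2 partner → self-condensation product (k = 2.78 × 10⁻⁴ /M/s)

At the asked time 4.23% of the partner charge stands free. The reach puts substrate at 45.7% once this flask has finished, and at 3000 min it holds 46.3%. For the neighbour with 4.40 equiv of partner the reach gives 4.38% of substrate; that flask holds 4.62% at 300 min, with 93.5% of first product.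

The readings are simulated with made-up constants.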